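**Retrosynthetic overview**

1. The strategy rests on the 2,3-dihydro-1,4-benzodioxine ring: O1 (on the arene carbon meta to the acrylate, bonded to C2–CO2H) and O4 (para, bonded to C3–aryl) are the two oxygens of one catechol, and the cis C2–C3 bond is a former Z-alkene.
2. Last disconnection: acidolysis of the two tert-butyl esters, the aryl ketal and the methoxymethyl ether of 18 gives 19.
3. Key disconnection (the only ring formed): O1–C2 and O4–C3 by [4+2] addition of Z-cinnamate 16 to o-quinone 17, made by anodic oxidation of the caffeoyl lactate catechol 11.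
4. 11 comes from 3,4-dihydroxybenzaldehyde and the malonic half-ester of (R)-aryllactate 7 (Knoevenagel–Doebner); 7 comes from methyl (R)-glycidate and an aryl Grignard reagent, so the lactate centre is taken from the chiral pool.
5. 16 comes from the acetonide of 3,4-dihydroxybenzaldehyde by Z-selective Horner–Wadsworth–Emmons olefination.

Key step: step 10

Remark: read from the SMILES, the target is (R) at the lactate carbon and (2S,3S), that is cis, at C2/C3 of the benzodioxine.
The bis(oxazoline) ligand is defined as the enantiomer that favours the (2S,3S) adduct in step 10. The sense of induction of this new reaction cannot be fixed in advance, and that enantiomer is chosen by trial.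

**Route**

Step 1
Reactants: 1 4-bromo-2-methoxyphenol
Product: 2 4-bromo-2-methoxy-1-(methoxymethoxy)benzene
Conditions: MeOCH2Cl, i-Pr2NEt, CH2Cl2, 0 °C → rt
Reagents that add atoms: chloromethyl methyl ether, COCCl
Why: O-alkylation of the phenol by the α-chloro ether (acetal formation through the oxocarbenium ion) should give the methoxymethyl ether, which masks the phenol through the Grignard, base and quinone steps and is removed in the final acidolysis.

Step 2
Reactants: 2 4-bromo-2-methoxy-1-(methoxymethoxy)benzene; 3 methyl (2R)-oxirane-2-carboxylate (methyl (R)-glycidate)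
Product: 5 methyl (2R)-2-hydroxy-3-[3-methoxy-4-(methoxymethoxy)phenyl]propanoate, via arylmagnesium bromide 4 (not isolated)
Conditions: Mg, BrCH2CH2Br (cat.), THF, 45 °C; then added to 3, CuBr·SMe2 (10 mol%), THF, −40 → −20 °C; H2O quench
Reagents that add atoms: none
Why: Copper-catalysed Grignard opening of the epoxide (SN2 at the unsubstituted C3) should outpace addition to the ester at low temperature, and since C2 is not touched the (R) configuration of the glycidate becomes the (R) lactate centre of the target.

Step 3
Reactants: 5 methyl (2R)-2-hydroxy-3-[3-methoxy-4-(methoxymethoxy)phenyl]propanoate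
Product: 6 (2R)-2-hydroxy-3-[3-methoxy-4-(methoxymethoxy)phenyl]propanoic acid
Conditions: LiOH·H2O, THF/H2O, 0 °C → rt; then cold 1 M HCl to pH 3
Reagents that add atoms: lithium hydroxide, [Li+].[OH-]
Why: Ester saponification by acyl–oxygen cleavage leaves the carbinol centre untouched, and the aryl methoxymethyl ether is stable to base and to brief cold dilute acid.

Step 4
Reactants: 6 (2R)-2-hydroxy-3-[3-methoxy-4-(methoxymethoxy)phenyl]propanoic acid
Product: 7 tert-butyl (2R)-2-hydroxy-3-[3-methoxy-4-(methoxymethoxy)phenyl]propanoate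
Conditions: Cl3CC(=NH)Ot-Bu, CH2Cl2/cyclohexane, rt
Reagents that add atoms: tert-butyl 2,2,2-trichloroacetimidate, CC(C)(C)OC(=N)C(Cl)(Cl)Cl
Why: The carboxylic acid itself protonates the imidate and the carboxylate captures the tert-butyl cation (esterification by a trichloroacetimidate), so without added Lewis acid the secondary alcohol and the acetal should remain untouched.

Step 5
Reactants: 7 tert-butyl (2R)-2-hydroxy-3-[3-methoxy-4-(methoxymethoxy)phenyl]propanoate; 8 Meldrum's acid (2,2-dimethyl-1,3-dioxane-4,6-dione)
Product: 9 3-{[(2R)-1-tert-butoxy-3-[3-methoxy-4-(methoxymethoxy)phenyl]-1-oxopropan-2-yl]oxy}-3-oxopropanoic acid (malonic half-ester)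
Conditions: toluene, 100 °C
Reagents that add atoms: none
Why: Alcoholysis of Meldrum's acid (acyl transfer with ring opening and loss of acetone) should give the malonic monoester of the hindered secondary alcohol without a coupling reagent and without touching the stereocentre.

Step 6
Reactants: 9 malonic half-ester; 10 3,4-dihydroxybenzaldehyde
Product: 11 (2R)-1-tert-butoxy-3-[3-methoxy-4-(methoxymethoxy)phenyl]-1-oxopropan-2-yl (2E)-3-(3,4-dihydroxyphenyl)prop-2-enoate
Conditions: pyridine, piperidine (cat.), 45 °C, Ar
Reagents that add atoms: none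
Why: Knoevenagel–Doebner condensation (iminium-catalysed condensation at the malonate CH2, then decarboxylative elimination in pyridine) should give the E-caffeate directly with the catechol free, the base being too weak to epimerise the α-acyloxy ester.

Step 7
Reactants: 10 3,4-dihydroxybenzaldehyde
Product: 12 2,2-dimethyl-1,3-benzodioxole-5-carbaldehyde
Conditions: Me2C(OMe)2, p-TsOH·H2O (cat.), benzene, reflux, Soxhlet with 4 Å molecular sieves; aqueous work-up
Reagents that add atoms: 2,2-dimethoxypropane, COC(C)(C)OC
Why: Acid-catalysed transketalisation, driven by removal of methanol, should close the five-membered aryl ketal on the catechol, and any dimethyl acetal formed at the aldehyde reverts on aqueous work-up.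

Step 8
Reactants: 13 diphenyl phosphonate (diphenyl phosphite); 14 tert-butyl bromoacetate
Product: 15 tert-butyl (diphenoxyphosphoryl)acetate
Conditions: Et3N, CH2Cl2, 0 °C → rt
Reagents that add atoms: none
Why: Michaelis–Becker-type P-alkylation, in which the amine makes the H-phosphonate nucleophilic at phosphorus and it displaces bromide from the α-bromo ester, should give the diaryl phosphonoacetate.

Step 9
Reactants: 12 2,2-dimethyl-1,3-benzodioxole-5-carbaldehyde; 15 tert-butyl (diphenoxyphosphoryl)acetate
Product: 16 tert-butyl (2Z)-3-(2,2-dimethyl-1,3-benzodioxol-5-yl)prop-2-enoate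
Conditions: NaH, THF, 0 °C; then 12, −78 → −20 °C; light excluded
Reagents that add atoms: none
Why: Horner–Wadsworth–Emmons olefination in its Z-selective diaryl phosphonate (Ando-type) form, where the aryloxy groups make collapse of the kinetically formed syn adduct faster than its reversal, should give mainly the Z-cinnamate, any E isomer being removed by chromatography.

Step 10
Reactants: 11 caffeoyl lactate catechol; 16 tert-butyl (2Z)-3-(2,2-dimethyl-1,3-benzodioxol-5-yl)prop-2-enoate
Product: 18 tert-butyl (2S,3S)-7-[(1E)-3-{[(2R)-1-tert-butoxy-3-[3-methoxy-4-(methoxymethoxy)phenyl]-1-oxopropan-2-yl]oxy}-3-oxoprop-1-en-1-yl]-3-(2,2-dimethyl-1,3-benzodioxol-5-yl)-2,3-dihydro-1,4-benzodioxine-2-carboxylate, via o-quinone 17 (not isolated)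
Conditions: (a) 11, divided cell, graphite-felt anode, Pt cathode, Bu4NOTf (0.1 M), 2,6-di-tert-butyl-4-methylpyridine, CH2Cl2, −40 °C, controlled potential at the catechol wave, 2 F/mol; (b) anolyte added to 16 (2 equiv), Cu(OTf)2 (20 mol%), 2,2′-(propane-2,2-diyl)bis(4-tert-butyl-4,5-dihydrooxazole) (22 mol%, of the handedness that delivers the (2S,3S) adduct), 4 Å molecular sieves, CH2Cl2, −60 → −20 °C, light excluded
Reagents that add atoms: none
Why: Proposed new method: two-electron anodic oxidation of the catechol, the most easily oxidised group (the hindered pyridine takes up the two protons and cannot bind copper), gives o-quinone 17, whose O=C–C=O unit, chelated and further activated by the bis(oxazoline)–Cu(OTf)2 complex, acts as an electron-poor heterodiene towards the aryl-donor Z-alkene 16 in an inverse-electron-demand hetero-Diels–Alder reaction. The closest known reactions are the stereospecific [4+2] additions of o-quinones to electron-rich styrenes and stilbenes, which give 2,3-dihydro-1,4-benzodioxines, and Cu(OTf)2–bis(oxazoline) catalysis of hetero-Diels–Alder reactions of chelating α-dicarbonyl-type heterodienes; a cinnamate ester as the 2π partner and ligand control of its facial approach have not been shown. The dioxane ring closes by this [4+2] cycloaddition, O1–C2 and O4–C3 forming on one face of the alkene in a single asynchronous event driven by rearomatisation of the quinone ring. Regiochemistry follows from polarisation: the alkene carbon α to the ester is the nucleophilic end because positive charge is best placed on the benzylic carbon next to the dioxygenated aryl, and it bonds first to the quinone oxygen meta to the acrylate chain, since attack there puts the developing phenoxide on the para oxygen in conjugation with the acrylate, which then closes on the benzylic carbon. The cis relation of C2 and C3 is set by the Z geometry of 16 through suprafacial addition and needs ring closure to outrun bond rotation in any zwitterion, which low temperature, the weakly polar solvent and the tight copper-bound ion pair are meant to secure. The (2S,3S) absolute configuration is set by which face of the alkene meets the quinone in the endo arrangement under the twofold-symmetric ligand on divalent copper; this is the least certain control element, and the fixed (R)-lactate centre makes the (2R,3R) cis isomer a diastereomer that should be separable by chromatography.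

Step 11
Reactants: 18 fully protected target
Product: 19 (2S,3S)-7-[(1E)-3-{[(1R)-1-carboxy-2-(4-hydroxy-3-methoxyphenyl)ethyl]oxy}-3-oxoprop-1-en-1-yl]-3-(3,4-dihydroxyphenyl)-2,3-dihydro-1,4-benzodioxine-2-carboxylic acid (CNP0249420.1)
Conditions: CF3CO2H/CH2Cl2/H2O (10:10:1), 0 °C → rt; evaporation below rt; reversed-phase HPLC
Reagents that add atoms: none
Why: Acidolysis should cleave the two tert-butyl esters by alkyl–oxygen fission and hydrolyse the aryl ketal and the methoxymethyl acetal through their oxocarbenium ions, while the acrylate ester and the cis-dioxane centres should persist because the adjacent carboxyl disfavours a benzylic cation at C3.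

**Compound list**

1 | 4-bromo-2-methoxyphenol | COc1cc(Br)ccc1O | starting material
2 | 4-bromo-2-methoxy-1-(methoxymethoxy)benzene | COCOc1ccc(Br)cc1OC | intermediate
3 | methyl (2R)-oxirane-2-carboxylate | COC(=O)[C@H]1CO1 | starting material
4 | [3-methoxy-4-(methoxymethoxy)phenyl]magnesium bromide | COCOc1ccc([Mg]Br)cc1OC | intermediate
5 | methyl (2R)-2-hydroxy-3-[3-methoxy-4-(methoxymethoxy)phenyl]propanoate | COCOc1ccc(C[C@@H](O)C(=O)OC)cc1OC | intermediate
6 | (2R)-2-hydroxy-3-[3-methoxy-4-(methoxymethoxy)phenyl]propanoic acid | COCOc1ccc(C[C@@H](O)C(=O)O)cc1OC | intermediate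
7 | tert-butyl (2R)-2-hydroxy-3-[3-methoxy-4-(methoxymethoxy)phenyl]propanoate | COCOc1ccc(C[C@@H](O)C(=O)OC(C)(C)C)cc1OC | intermediate
8 | Meldrum's acid (2,2-dimethyl-1,3-dioxane-4,6-dione) | CC1(C)OC(=O)CC(=O)O1 | starting material
9 | 3-{[(2R)-1-tert-butoxy-3-[3-methoxy-4-(methoxymethoxy)phenyl]-1-oxopropan-2-yl]oxy}-3-oxopropanoic acid | COCOc1ccc(C[C@@H](OC(=O)CC(=O)O)C(=O)OC(C)(C)C)cc1OC | intermediate
10 | 3,4-dihydroxybenzaldehyde | O=Cc1ccc(O)c(O)c1 | starting material
11 | (2R)-1-tert-butoxy-3-[3-methoxy-4-(methoxymethoxy)phenyl]-1-oxopropan-2-yl (2E)-3-(3,4-dihydroxyphenyl)prop-2-enoate | COc1cc(C[C@@H](OC(=O)/C=C/c2ccc(O)c(O)c2)C(=O)OC(C)(C)C)ccc1OCOC | intermediate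
12 | 2,2-dimethyl-1,3-benzodioxole-5-carbaldehyde | CC1(C)Oc2ccc(C=O)cc2O1 | intermediate
13 | diphenyl phosphonate (diphenyl phosphite) | O=[PH](Oc1ccccc1)Oc1ccccc1 | starting material
14 | tert-butyl bromoacetate | CC(C)(C)OC(=O)CBr | starting material
15 | tert-butyl (diphenoxyphosphoryl)acetate | CC(C)(C)OC(=O)CP(=O)(Oc1ccccc1)Oc1ccccc1 | intermediate
16 | tert-butyl (2Z)-3-(2,2-dimethyl-1,3-benzodioxol-5-yl)prop-2-enoate | CC(C)(C)OC(=O)/C=C\c1ccc2c(c1)OC(C)(C)O2 | intermediate
17 | (2R)-1-tert-butoxy-3-[3-methoxy-4-(methoxymethoxy)phenyl]-1-oxopropan-2-yl (2E)-3-(3,4-dioxocyclohexa-1,5-dien-1-yl)prop-2-enoate | COc1cc(C[C@@H](OC(=O)/C=C/C2=CC(=O)C(=O)C=C2)C(=O)OC(C)(C)C)ccc1OCOC | intermediate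
18 | tert-butyl (2S,3S)-7-[(1E)-3-{[(2R)-1-tert-butoxy-3-[3-methoxy-4-(methoxymethoxy)phenyl]-1-oxopropan-2-yl]oxy}-3-oxoprop-1-en-1-yl]-3-(2,2-dimethyl-1,3-benzodioxol-5-yl)-2,3-dihydro-1,4-benzodioxine-2-carboxylate | COc1cc(C[C@@H](OC(=O)/C=C/c2ccc3c(c2)O[C@H](C(=O)OC(C)(C)C)[C@H](c2ccc4c(c2)OC(C)(C)O4)O3)C(=O)OC(C)(C)C)ccc1OCOC | intermediate
19 | (2S,3S)-7-[(1E)-3-{[(1R)-1-carboxy-2-(4-hydroxy-3-methoxyphenyl)ethyl]oxy}-3-oxoprop-1-en-1-yl]-3-(3,4-dihydroxyphenyl)-2,3-dihydro-1,4-benzodioxine-2-carboxylic acid | COc1cc(C[C@@H](OC(=O)/C=C/c2ccc3c(c2)O[C@H](C(=O)O)[C@H](c2ccc(O)c(O)c2)O3)C(=O)O)ccc1O | target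

**Step count and risks**

Total step count: 11. Longest linear sequence: 8 steps (steps 1–6, 10, 11).

Steps most likely to fail:

1. Step 10 (the step that goes beyond known chemistry).
   - What may go wrong: the ester-deactivated alkene may add too slowly, so the quinone is lost to self-condensation; a long-lived zwitterion may rotate before ring closure and leak to the trans isomer; the Z-alkene may isomerise by electron transfer or Lewis acid before it adds; face selection by the ligand may be weak.
   - Fallback (known chemistry): the 2π partner is changed to an electron-rich Z-propenylarene of the class known to add to o-quinones, and the carboxyl oxidation level is introduced after the ring is built. It sets out from 16 and 11. i-Bu2AlH (CH2Cl2, −78 °C) should reduce 16 to (2Z)-3-(2,2-dimethyl-1,3-benzodioxol-5-yl)prop-2-en-1-ol F1, and t-BuMe2SiCl/imidazole (DMF) should give tert-butyl{[(2Z)-3-(2,2-dimethyl-1,3-benzodioxol-5-yl)prop-2-en-1-yl]oxy}dimethylsilane F2. o-Quinone 17, generated from 11 as in step 10(a), is combined with F2 in CH2Cl2 without Lewis acid (−40 °C → rt). This stereospecific thermal [4+2] should give the cis (2R,3S)-2-(silyloxymethyl)benzodioxine F3, with the same regiochemistry, since the carbon bearing CH2OSi is the nucleophilic end. The two cis diastereomers would be separated by preparative HPLC with the help of the (R)-lactate centre. Bu4NF/AcOH (THF, 0 °C) should free the cis (2R,3S) primary alcohol F4. TEMPO/iodobenzene diacetate (CH2Cl2, 0 °C) should give the cis (2S,3S) C2 aldehyde F5 (not isolated, kept cold and free of base to avoid epimerisation at C2). NaClO2/NaH2PO4/2-methyl-2-butene (t-BuOH/H2O) should oxidise it to the cis (2S,3S) C2 carboxylic acid F6. The acidolysis of step 11 applied to F6 comes back to the route at 19.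

2. Step 11.
   - What may go wrong: strong protic acid may open the benzylic C3–O4 bond reversibly, with cis-to-trans epimerisation, and the freed catechol may capture tert-butyl cation or formaldehyde.
   - Fallback: the one-pot protic acidolysis is replaced by silyl-transfer dealkylation followed by weak-acid ketal hydrolysis. It sets out from 18. Me3SiOTf/2,6-lutidine (CH2Cl2, 0 °C → rt), a reagent pair known to exchange tert-butyl esters and methoxymethyl ethers for silyl groups, should give the bis(trimethylsilyl) ester trimethylsilyl aryl ether F7 (not isolated). Aqueous work-up at pH 4 should hydrolyse it to the ketal-protected (2S,3S) diacid phenol F8. The aryl ketal is then hydrolysed in AcOH/H2O (4:1, 60 °C), which comes back to the route at 19.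

3. Step 9.
   - What may go wrong: incomplete Z selectivity in the olefination, and Z-to-E isomerisation of the electron-rich cinnamate by light or traces of acid during isolation; any E isomer carried on would give trans-benzodioxine in step 10.
   - Fallback: the Z geometry is fixed by syn semi-hydrogenation of an alkyne. It sets out from 12. Ohira–Bestmann homologation (dimethyl (1-diazo-2-oxopropyl)phosphonate, K2CO3, MeOH) should give 5-ethynyl-2,2-dimethyl-1,3-benzodioxole F9. n-BuLi (THF, −78 °C) gives [(2,2-dimethyl-1,3-benzodioxol-5-yl)ethynyl]lithium F10 (not isolated), which di-tert-butyl dicarbonate should acylate to tert-butyl 3-(2,2-dimethyl-1,3-benzodioxol-5-yl)prop-2-ynoate F11. Semi-hydrogenation (H2, Pd/CaCO3 poisoned with Pb(OAc)2, quinoline, EtOAc), stopped at one equivalent of H2, comes back to the route at 16.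

**Further compounds**

F1 | step 10 | (2Z)-3-(2,2-dimethyl-1,3-benzodioxol-5-yl)prop-2-en-1-ol | OC/C=C\c1ccc2c(c1)OC(C)(C)O2
F2 | step 10 | tert-butyl{[(2Z)-3-(2,2-dimethyl-1,3-benzodioxol-5-yl)prop-2-en-1-yl]oxy}dimethylsilane | CC(C)(C)[Si](C)(C)OC/C=C\c1ccc2c(c1)OC(C)(C)O2
F3 | step 10 | cis (2R,3S) analogue of 18 with CH2OSiMe2t-Bu in place of CO2t-Bu at C2 | COc1cc(C[C@@H](OC(=O)/C=C/c2ccc3c(c2)O[C@H](CO[Si](C)(C)C(C)(C)C)[C@H](c2ccc4c(c2)OC(C)(C)O4)O3)C(=O)OC(C)(C)C)ccc1OCOC
F4 | step 10 | cis (2R,3S) analogue of 18 with CH2OH at C2 | COc1cc(C[C@@H](OC(=O)/C=C/c2ccc3c(c2)O[C@H](CO)[C@H](c2ccc4c(c2)OC(C)(C)O4)O3)C(=O)OC(C)(C)C)ccc1OCOC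
F5 | step 10 | cis (2S,3S) analogue of 18 with CHO at C2 | COc1cc(C[C@@H](OC(=O)/C=C/c2ccc3c(c2)O[C@H](C=O)[C@H](c2ccc4c(c2)OC(C)(C)O4)O3)C(=O)OC(C)(C)C)ccc1OCOC
F6 | step 10 | cis (2S,3S) analogue of 18 with CO2H at C2 | COc1cc(C[C@@H](OC(=O)/C=C/c2ccc3c(c2)O[C@H](C(=O)O)[C@H](c2ccc4c(c2)OC(C)(C)O4)O3)C(=O)OC(C)(C)C)ccc1OCOC
F7 | step 11 | bis(trimethylsilyl) ester trimethylsilyl aryl ether of the ketal-protected target | COc1cc(C[C@@H](OC(=O)/C=C/c2ccc3c(c2)O[C@H](C(=O)O[Si](C)(C)C)[C@H](c2ccc4c(c2)OC(C)(C)O4)O3)C(=O)O[Si](C)(C)C)ccc1O[Si](C)(C)C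
F8 | step 11 | ketal-protected (2S,3S) diacid phenol | COc1cc(C[C@@H](OC(=O)/C=C/c2ccc3c(c2)O[C@H](C(=O)O)[C@H](c2ccc4c(c2)OC(C)(C)O4)O3)C(=O)O)ccc1O
F9 | step 9 | 5-ethynyl-2,2-dimethyl-1,3-benzodioxole | C#Cc1ccc2c(c1)OC(C)(C)O2
F10 | step 9 | [(2,2-dimethyl-1,3-benzodioxol-5-yl)ethynyl]lithium | [Li]C#Cc1ccc2c(c1)OC(C)(C)O2
F11 | step 9 | tert-butyl 3-(2,2-dimethyl-1,3-benzodioxol-5-yl)prop-2-ynoate | CC(C)(C)OC(=O)C#Cc1ccc2c(c1)OC(C)(C)O2
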